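**Retrosynthetic overview**

1. The target is taken back to its 7-O-triisopropylsilyl ether; the geranyl ether is carried from the first step.
2. Key disconnection C2–C3 (flavanone numbering): the pyranone ring is closed by a catalytic enantioselective Petasis–Ferrier-type [1,3] O-to-C rearrangement of a racemic 2-aryl-4-methylidene-4H-1,3-benzodioxine. The acetal bond O3–C2 of this temporary dioxine ring is absent from the target, is made on purpose, and is traded for the C2–C3 bond.
3. Enabling feature: the acetal carbon C2 carries the aryl oxygen O1, the 4-geranyloxyphenyl ring and, through O3, the exocyclic enol ether C4=CH2 on the same benzene ring. Ionization of C2–O3 therefore gives an O-aryl oxocarbenium ion and the enol of the ortho acetyl group in one molecule, and their only productive recombination is the six-membered C2–C3 closure.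
4. The enol acetal comes from methylenation of the lactone C=O of a 2-aryl-4H-1,3-benzodioxin-4-one, which is the acetal of 2-hydroxy-4-(triisopropylsilyloxy)benzoic acid with 4-(geranyloxy)benzaldehyde (from 4-hydroxybenzaldehyde and geranyl bromide).
5. Ring order: both benzene rings are bought; the temporary 1,3-dioxin-4-one ring is formed first (step 3); the pyran-4-one ring is formed last (step 5), in the same event that opens the dioxine ring.

Key step: step 5

Remark on the chemistry: geranyl = (2E)-3,7-dimethylocta-2,6-dien-1-yl; the sense of induction of the chiral acid in step 5 cannot be predicted with certainty, so its enantiomer is chosen, after a first run shows the sense, to deliver the (S)-ketone.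

**Route**

Step 1
Reactants: 1 4-hydroxybenzaldehyde; 2 geranyl bromide
Product: 3 4-(geranyloxy)benzaldehyde
Conditions: K2CO3, acetone, reflux
Reagents that add atoms: none
Why: Williamson ether synthesis, in which the phenoxide of 1 displaces the primary allylic bromide of 2 by SN2 and the E-alkene is not touched.

Step 2
Reactants: 4 2,4-dihydroxybenzoic acid
Product: 6 2-hydroxy-4-(triisopropylsilyloxy)benzoic acid, via silyl ester 5 (not isolated)
Conditions: iPr3SiCl (2.1 equiv), imidazole, DMF, 0 °C to rt; then AcOH/THF/H2O (3:1:1), rt
Reagents that add atoms: triisopropylsilyl chloride, CC(C)[Si](Cl)(C(C)C)C(C)C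
Why: Chemoselective silylation followed by silyl ester hydrolysis: the bulky silyl chloride should take the carboxyl group and the free 4-hydroxyl but spare the hindered 2-hydroxyl that is hydrogen-bonded to the carbonyl, and aqueous acetic acid should then cleave only the labile silyl ester.

Step 3
Reactants: 6 2-hydroxy-4-(triisopropylsilyloxy)benzoic acid; 3 4-(geranyloxy)benzaldehyde
Product: 8 racemic 2-[4-(geranyloxy)phenyl]-7-(triisopropylsilyloxy)-4H-1,3-benzodioxin-4-one, via bis(trimethylsilyl) derivative 7 (not isolated)
Conditions: (Me3Si)2NH, cat. Me3SiCl, CH2Cl2, 40 °C, then evaporation; 3, Me3SiOTf (10 mol%), CH2Cl2, −78 to −40 °C; pyridine quench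
Reagents that add atoms: none
Why: Noyori-type acetalization of a bis-silylated hydroxy acid with an aldehyde (the dioxanone-forming step of the Petasis–Ferrier sequence, applied to a salicylic acid) is driven by formation of hexamethyldisiloxane at low temperature, and the new acetal centre is formed racemic, which is of no consequence because step 5 erases it.

Step 4
Reactants: 8 racemic 2-[4-(geranyloxy)phenyl]-7-(triisopropylsilyloxy)-4H-1,3-benzodioxin-4-one
Product: 9 racemic 2-[4-(geranyloxy)phenyl]-4-methylidene-7-(triisopropylsilyloxy)-4H-1,3-benzodioxine
Conditions: Cp2TiMe2 (2.5 equiv), toluene/THF, 65 °C, dark; filtration through basic alumina (hexane, 1% Et3N)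
Reagents that add atoms: dimethyltitanocene (gives the CH2 group), C[Ti](C)(C1C=CC=C1)C1C=CC=C1
Why: Petasis methylenation, in which Cp2Ti=CH2 formed thermally from Cp2TiMe2 should convert the lactone carbonyl into the exocyclic enol ether under non-acidic, non-basic conditions that leave the acylal, the trisubstituted alkenes and the aryl silyl ether intact.

Step 5
Reactants: 9 racemic 2-[4-(geranyloxy)phenyl]-4-methylidene-7-(triisopropylsilyloxy)-4H-1,3-benzodioxine
Product: 11 (2S)-2-[4-(geranyloxy)phenyl]-7-(triisopropylsilyloxy)chroman-4-one, via oxocarbenium enol ion pair 10 (not isolated)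
Conditions: 3,3'-bis(2,4,6-triisopropylphenyl)-1,1'-binaphthyl-2,2'-diyl hydrogen phosphate [TRIP] (5 mol%, the enantiomer that delivers 11), 5 Å MS, toluene (0.02 M), −40 °C
Reagents that add atoms: none
Why: Proposed new method: the chiral phosphoric acid protonates the enol-ether oxygen O3 of 9 and the acetal bond C2–O3 breaks heterolytically, helped by the lone pair of the aryl oxygen O1 and by the 4-alkoxyphenyl ring, to give ion pair 10, in which an O-aryl oxocarbenium ion and the enol of the ortho acetyl group sit on the same benzene ring and are both held by the chiral phosphate; the enol carbon then adds to the oxocarbenium carbon to form the C2–C3 bond and the protonated ketone returns the proton to the catalyst. The closest known reaction types are the Lewis-acid Petasis–Ferrier rearrangement of 4-methylidene-1,3-dioxanes to tetrahydropyran-4-ones and the chiral-phosphoric-acid-catalysed [1,3] O-to-C (Petasis–Ferrier-type and aza-Petasis–Ferrier) rearrangements of vinyl acetals and hemiaminal vinyl ethers; what is new is the benzo-fused substrate and the enantioselective formation of a chroman-4-one. The pyranone ring closes by 6-(enolendo)-endo-trig attack of the enol on the oxocarbenium ion (an intramolecular Mukaiyama–Prins-type aldol step) while the temporary dioxine ring opens. The acetal stereocentre of racemic 9 is destroyed in planar 10, so both enantiomers converge, and the C2 configuration of 11 is set by the catalyst alone: the phosphate, hydrogen-bonded to the enol O–H and paired with the cation, should leave one face of the oxocarbenium carbon open to the tethered enol. The step needs ionization at C2 to beat C-protonation of the enol ether, intramolecular C-attack to beat capture of the cation by water or by another arene, and the product to keep its configuration; the doubly stabilized acetal carbon, the ortho tether (O-attack merely re-forms 9, and a cation diverted by C-protonation can re-enter through acid-catalysed enolization), the dry, dilute, non-nucleophilic medium and the weak acid at low temperature, which should leave the geranyl alkenes, the allylic aryl ether, the silyl ether and the flavanone untouched, are meant to secure this.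

Step 6
Reactants: 11 (2S)-2-[4-(geranyloxy)phenyl]-7-(triisopropylsilyloxy)chroman-4-one
Product: 12 (2S)-2-[4-(geranyloxy)phenyl]-7-hydroxychroman-4-one (CNP0302343.1)
Conditions: Bu4NF/AcOH (1:1), THF, 0 °C
Reagents that add atoms: none
Why: Fluoride-induced cleavage of the aryl silyl ether, buffered with acetic acid so that no free phenoxide or enolate can open the pyranone ring by retro-oxa-Michael reaction and erode the C2 configuration, with the geranyl ether inert to fluoride.

**Compound list**

1 | 4-hydroxybenzaldehyde | O=Cc1ccc(O)cc1 | starting material
2 | geranyl bromide, (2E)-1-bromo-3,7-dimethylocta-2,6-diene | CC(C)=CCC/C(C)=C/CBr | starting material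
3 | 4-(geranyloxy)benzaldehyde | CC(C)=CCC/C(C)=C/COc1ccc(C=O)cc1 | intermediate
4 | 2,4-dihydroxybenzoic acid | O=C(O)c1ccc(O)cc1O | starting material
5 | triisopropylsilyl 2-hydroxy-4-(triisopropylsilyloxy)benzoate | CC(C)[Si](OC(=O)c1ccc(O[Si](C(C)C)(C(C)C)C(C)C)cc1O)(C(C)C)C(C)C | intermediate
6 | 2-hydroxy-4-(triisopropylsilyloxy)benzoic acid | O=C(O)c1ccc(O[Si](C(C)C)(C(C)C)C(C)C)cc1O | intermediate
7 | trimethylsilyl 4-(triisopropylsilyloxy)-2-(trimethylsilyloxy)benzoate | C[Si](C)(C)OC(=O)c1ccc(O[Si](C(C)C)(C(C)C)C(C)C)cc1O[Si](C)(C)C | intermediate
8 | racemic 2-[4-(geranyloxy)phenyl]-7-(triisopropylsilyloxy)-4H-1,3-benzodioxin-4-one | CC(C)=CCC/C(C)=C/COc1ccc(C2OC(=O)c3ccc(O[Si](C(C)C)(C(C)C)C(C)C)cc3O2)cc1 | intermediate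
9 | racemic 2-[4-(geranyloxy)phenyl]-4-methylidene-7-(triisopropylsilyloxy)-4H-1,3-benzodioxine | CC(C)=CCC/C(C)=C/COc1ccc(C2OC(=C)c3ccc(O[Si](C(C)C)(C(C)C)C(C)C)cc3O2)cc1 | intermediate
10 | ion pair of the O-[2-(1-hydroxyvinyl)-5-(triisopropylsilyloxy)phenyl] oxocarbenium ion of 4-(geranyloxy)benzaldehyde with the phosphate of the catalyst (axial configuration of the anion as in the catalyst, not shown in the SMILES) | CC(C)=CCC/C(C)=C/COc1ccc(C=[O+]c2cc(O[Si](C(C)C)(C(C)C)C(C)C)ccc2C(=C)O)cc1.CC(C)c1cc(C(C)C)c(-c2cc3ccccc3c3c2OP(=O)([O-])Oc2c(-c4c(C(C)C)cc(C(C)C)cc4C(C)C)cc4ccccc4c2-3)c(C(C)C)c1 | intermediate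
11 | (2S)-2-[4-(geranyloxy)phenyl]-7-(triisopropylsilyloxy)chroman-4-one | CC(C)=CCC/C(C)=C/COc1ccc([C@@H]2CC(=O)c3ccc(O[Si](C(C)C)(C(C)C)C(C)C)cc3O2)cc1 | intermediate
12 | (2S)-2-[4-(geranyloxy)phenyl]-7-hydroxychroman-4-one (CNP0302343.1) | CC(C)=CCC/C(C)=C/COc1ccc([C@@H]2CC(=O)c3ccc(O)cc3O2)cc1 | target

**Count and risks**

Total step count: 6. Longest linear sequence: 5 steps (4 → 6 → 8 → 9 → 11 → 12; equally 1 → 3 → 8 → 9 → 11 → 12).

Steps most likely to fail:

1. Step 5 (Proposed new method). What may go wrong: poor facial selectivity in the collapse of the ion pair, or diversion of the cation (C-protonation of the enol ether, then hydrolysis) before the C–C bond forms. The fallback uses known chemistry and sets out from 9. The classical Lewis-acid Petasis–Ferrier conditions (Me2AlCl, CH2Cl2, −78 °C) should convert 9 into racemic 2-[4-(geranyloxy)phenyl]-7-(triisopropylsilyloxy)chroman-4-one F1. F1 is then resolved kinetically by asymmetric transfer hydrogenation (RhCl(C5Me5)[(R,R)-TsDPEN], HCO2H/Et3N, EtOAc, rt, stopped near half conversion; the ligand antipode is the one that reduces the (R)-ketone faster, (R,R) by the usual model). This should turn the (R)-enantiomer into cis-(2R,4R)-2-[4-(geranyloxy)phenyl]-7-(triisopropylsilyloxy)chroman-4-ol F2 and leave the (S)-ketone, which after chromatography is 11, where the route is rejoined.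

2. Step 3. What may go wrong: incomplete acetal formation, because the aryl silyl ether and the donor-substituted aldehyde are both sluggish partners, with competing Lewis-acid ionization of the allylic aryl ether (loss of the geranyl group) and hydrolysis of the acylal on isolation. The fallback sets out from 3 and drops silyl transfer and the Lewis acid. Aldehyde 3 is converted with HC(OMe)3 and cat. pyridinium p-toluenesulfonate in MeOH into 1-(dimethoxymethyl)-4-(geranyloxy)benzene F3. F3 is then exchanged with acid 6 under cat. pyridinium p-toluenesulfonate in toluene at 60 °C, with methanol removed continuously (reduced pressure or 4 Å sieves), so that the equilibrium is driven toward the cyclic acylal. This should give 8, where the route is rejoined.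

3. Step 4. What may go wrong: thermal ionization or cycloreversion of the donor-substituted acylal while the titanium methylidene is generated at 65 °C, and acid-triggered collapse of the enol acetal on isolation (hydrolysis or premature racemic rearrangement). If the enol acetal cannot be secured, the rearrangement has no entry, and the fallback reaches 11 by the established catalytic asymmetric conjugate addition of arylboronic acids to chromones, which forms the C2–aryl bond instead. It sets out from 2. Commercial 4-hydroxyphenylboronic acid is O-alkylated with 2 (K2CO3, acetone) to [4-(geranyloxy)phenyl]boronic acid F4. Commercial 7-hydroxy-4H-chromen-4-one is silylated (iPr3SiCl, imidazole, DMF) to 7-(triisopropylsilyloxy)-4H-chromen-4-one F5. F4 is then added to F5 with Pd(OCOCF3)2 (5 mol%), (R)-4-tert-butyl-2-(pyridin-2-yl)-4,5-dihydrooxazole or its antipode (whichever delivers the (S)-flavanone), NH4PF6 and H2O in ClCH2CH2Cl at 60 °C. This should give 11, where the route is rejoined.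

Further compounds
F1 | step 5 | racemic 2-[4-(geranyloxy)phenyl]-7-(triisopropylsilyloxy)chroman-4-one | CC(C)=CCC/C(C)=C/COc1ccc(C2CC(=O)c3ccc(O[Si](C(C)C)(C(C)C)C(C)C)cc3O2)cc1
F2 | step 5 | cis-(2R,4R)-2-[4-(geranyloxy)phenyl]-7-(triisopropylsilyloxy)chroman-4-ol | CC(C)=CCC/C(C)=C/COc1ccc([C@H]2C[C@@H](O)c3ccc(O[Si](C(C)C)(C(C)C)C(C)C)cc3O2)cc1
F3 | step 3 | 1-(dimethoxymethyl)-4-(geranyloxy)benzene | CC(C)=CCC/C(C)=C/COc1ccc(C(OC)OC)cc1
F4 | step 4 | [4-(geranyloxy)phenyl]boronic acid | CC(C)=CCC/C(C)=C/COc1ccc(B(O)O)cc1
F5 | step 4 | 7-(triisopropylsilyloxy)-4H-chromen-4-one | O=c1ccoc2cc(O[Si](C(C)C)(C(C)C)C(C)C)ccc12
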